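**Assumption:** Guidongnin is the 6,7-seco-ent-kaurane 6,19- and 7,20-bislactone bearing 11-OH, 15-OH and the Δ16 exocyclic methylene, with the absolute configuration of the given SMILES. The catalyst hands (the chiral oxazaborolidinium in Step 2, (R)-BINAP in Step 9) are assumed to give the enantiomers drawn.

## Retrosynthetic overview
1. Target ⇐ late-stage C15 allylic oxidation (SeO2, then Luche reduction). The D ring and C8 quaternary centre come from Pd(II)-mediated oxidative cycloalkenylation of the δ-lactone silyl ketene acetal onto a C13 isopropenyl group.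
2. Ring C, with C11–OH, ⇐ SmI2 6-endo ketyl–enoate cyclization of an aldehyde onto a spiro α,β-unsaturated δ-lactone, forming C9–C11.
3. The spiro δ-lactone ⇐ Michael addition of the C20 aldehyde to methyl acrylate, which sets the C10 quaternary centre anti to the axial C19–O. Then come reduction/lactonization, α-alkylation with a chiral iodide (C13 set by Rh-catalysed asymmetric 1,4-addition) and selenoxide dehydrogenation.
4. Ring A plus the 6,19-lactone (C4, C5) ⇐ catalytic enantioselective Diels–Alder of 4-methylfuran-2(5H)-one with (2E)-TBSOCH2CH=CH–CH=CH2 (the proposed new step).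
5. Ring order: A/γ-lactone → spiro δ-lactone → ring C → ring D (bridge) → C15 oxidation.

## Route

**Step 1**
Reactants: 1, (2E)-penta-2,4-dien-1-ol
Product: 2, TBS ether of 1
Conditions: TBSCl, imidazole, CH2Cl2, 0 °C → rt
Reagents that add atoms: TBSCl, CC(C)(C)[Si](C)(C)Cl
Why: Silylation of the primary alcohol (silyl protection) masks it for the Lewis-acid Diels–Alder.

**Step 2**
Reactants: 2; 3, 4-methylfuran-2(5H)-one
Product: 4, cis-fused bicyclic γ-lactone. In kaurane numbering C4 carries the C18 methyl and C19H2–O–C6(=O)–C5. C19, C6 and C20 (CH2OTBS on C10) are on one face; C18 and H5 are on the other. The Δ1 alkene is in ring A.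
Conditions: chiral cationic oxazaborolidinium·NTf2⁻ (20 mol%, from (S)-diphenylprolinol-derived B-aryl oxazaborolidine + HNTf2), CH2Cl2, −30 °C, 4 d
Reagents that add atoms: none
Why: A normal-demand, endo, "ortho"-selective Diels–Alder builds ring A, the cis-fused 6,19-lactone and the C4 quaternary and C5 stereocentres in one operation, and C10 epimers converge at Step 5. Proposed new method: the cationic Lewis acid binds the lactone C=O and lowers the LUMO of the trisubstituted butenolide C=C. The diene's CH2 terminus attacks the β-carbon (C4, forming the quaternary centre) while the substituted terminus closes onto C5, and the catalyst aryl group shields one enantioface. The closest known reactions are oxazaborolidinium-catalysed Diels–Alder of α,β-unsaturated lactones/esters and Lewis-acid Diels–Alder of 2(5H)-furanones, not yet shown for a β-substituted butenolide with an acyclic 1-substituted diene forming an all-carbon quaternary centre.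

**Step 3**
Reactants: 4
Product: 5, saturated lactone (ring A alkene reduced; stereocentres unchanged)
Conditions: H2 (1 atm), 10% Pd/C, EtOAc, rt
Reagents that add atoms: none
Why: Catalytic hydrogenation of the isolated cis-disubstituted alkene leaves the lactone and silyl ether untouched; no new stereocentre forms.

**Step 4**
Reactants: 5
Product: 6, primary alcohol (C20–OH)
Conditions: HF·pyridine, THF/pyridine, 0 °C → rt
Reagents that add atoms: none
Why: Mildly acidic fluoride desilylation avoids alkoxide-mediated translactonization onto the C6 lactone.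

**Step 5**
Reactants: 6
Product: 7, aldehyde (C20 CHO; C10 epimerizable, drawn unspecified)
Conditions: Dess–Martin periodinane, NaHCO3, CH2Cl2, rt
Reagents that add atoms: none
Why: Dess–Martin oxidation gives an α-branched aldehyde whose C10 epimers converge, so the diene geometry and endo/exo ratio of Step 2 do not matter.

**Step 6**
Reactants: 7; 8, methyl acrylate
Product: 9, aldehyde with C10 quaternary (CH2CH2CO2Me on the face opposite C19/C20; γ-lactone intact)
Conditions: DBU (0.2 equiv), THF, 25 → 50 °C
Reagents that add atoms: none (methyl acrylate is reactant 8)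
Why: Base-catalysed Michael addition of the aldehyde enolate/enamine occurs from the face anti to the axial C19–O that blocks the 1,3-diaxial side, setting C10 (C9 up, C20 down); the aldehyde is far more acidic than the hindered lactone C5–H, so only it enolizes.

**Step 7**
Reactants: 9
Product: 10, bis-lactone: spiro-δ-lactone (C7(=O)–O–C20 ring, C8H2–C9H2) plus the 6,19-γ-lactone
Conditions: NaBH4, MeOH, 0 °C; then DBU (cat.), toluene, 60 °C
Reagents that add atoms: none
Why: NaBH4 reduces only the aldehyde (chemoselective reduction), and the neopentyl hydroxy-ester closes to the δ-lactone (Thorpe–Ingold lactonization).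

**Step 8**
Reactants: 11, (tert-butyldimethylsilyloxy)acetaldehyde; 12, methyl (triphenylphosphoranylidene)acetate
Product: 13, methyl (E)-4-(TBSO)but-2-enoate
Conditions: CH2Cl2, rt
Reagents that add atoms: none
Why: Wittig olefination with a stabilized ylide gives the (E)-enoate.

**Step 9**
Reactants: 13; 14, isopropenylboronic acid pinacol ester
Product: 15, methyl (S)-3-isopropenyl-4-(TBSO)butanoate (future C13 stereocentre)
Conditions: [Rh(cod)Cl]2 (1.5 mol%), (R)-BINAP (3.3 mol%), aq. KOH, dioxane, 50 °C
Reagents that add atoms: none (boronate is reactant 14)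
Why: Hayashi–Miyaura Rh-catalysed asymmetric 1,4-addition places the isopropenyl group at the β-carbon (C13) with the BINAP-controlled face.

**Step 10**
Reactants: 15
Product: 16, aldehyde (C11 CHO)
Conditions: DIBAL-H, CH2Cl2, −78 °C
Reagents that add atoms: none
Why: DIBAL-H reduction of an ester to the aldehyde at low temperature; the stereocentre is untouched.

**Step 11**
Reactants: 16
Product: 17, dimethyl acetal
Conditions: HC(OMe)3, PPTS (cat.), CH2Cl2, rt
Reagents that add atoms: trimethyl orthoformate, COC(OC)OC
Why: Acetalization protects the aldehyde through the later enolate chemistry.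

**Step 12**
Reactants: 17
Product: 18, alcohol (C14–OH)
Conditions: TBAF, THF, 0 °C
Reagents that add atoms: none
Why: Fluoride desilylation leaves the acetal and isopropenyl group intact.

**Step 13**
Reactants: 18
Product: 19, (S)-1-iodo-2-isopropenyl-4,4-dimethoxybutane
Conditions: I2, PPh3, imidazole, CH2Cl2, 0 °C
Reagents that add atoms: iodine, II
Why: Appel/Garegg–Samuelsson iodination of the primary alcohol proceeds by SN2 at the achiral CH2, so the stereocentre is retained.

**Step 14**
Reactants: 10; 19
Product: 20, δ-lactone alkylated at C8 (C8 epimeric, unspecified)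
Conditions: LDA (1.05 equiv), HMPA, THF, −78 → −20 °C
Reagents that add atoms: none
Why: The kinetic lactone enolate at the unhindered α-CH2 (C8) alkylates by SN2, while the hindered tertiary γ-lactone C5–H is not deprotonated; C8 epimers are irrelevant because Step 16 removes that stereocentre.

**Step 15**
Reactants: 20
Product: 21, α-phenylseleno lactone
Conditions: LDA, THF, −78 °C; then PhSeCl
Reagents that add atoms: benzeneselenenyl chloride, Cl[Se]c1ccccc1
Why: Enolate selenation (Reich–Sharpless α-selenenylation) prepares the dehydrogenation.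

**Step 16**
Reactants: 21
Product: 22, spiro α,β-unsaturated δ-lactone (C8=C9)
Conditions: 30% H2O2, pyridine, CH2Cl2, 0 °C → rt
Reagents that add atoms: none
Why: Selenoxide syn-elimination toward the ring C9–H gives the conjugated endocyclic enoate needed as the ketyl acceptor.

**Step 17**
Reactants: 22
Product: 23, aldehyde (C11 CHO)
Conditions: TESOTf, 2,4,6-collidine, CH2Cl2, 0 °C; then H2O
Reagents that add atoms: water, O
Why: Fujioka–Kita deprotection of the dimethyl acetal via a collidinium intermediate is mild toward the lactones and the alkene.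

**Step 18**
Reactants: 23
Product: 24, tetracycle with ring C formed (C9–C11 bond), C11–OH (epimeric, unspecified) and C8–H
Conditions: SmI2 (3.5 equiv), HMPA, t-BuOH, THF, −78 °C
Reagents that add atoms: none
Why: A SmI2 ketyl–olefin radical cyclization (6-endo onto the enoate β-carbon) closes ring C through a chair-like transition state with the isopropenyl group pseudo-equatorial, fixing C9 trans-1,4 to C13; C11 is corrected in Steps 19–20 and C8 is reset in Step 22.

**Step 19**
Reactants: 24
Product: 25, C11 ketone
Conditions: Dess–Martin periodinane, NaHCO3, CH2Cl2, rt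
Reagents that add atoms: none
Why: Oxidation makes the C11 configuration irrelevant, converging any epimer mixture from Step 18.

**Step 20**
Reactants: 25
Product: 26, C11 alcohol with OH on the same face as C10 and C7 (axial in this conformer, equatorial in the final bicycle)
Conditions: L-Selectride, THF, −78 °C
Reagents that add atoms: none
Why: The bulky trialkylborohydride attacks equatorially and delivers the axial alcohol; the lactones survive at −78 °C.

**Step 21**
Reactants: 26
Product: 27, C11 TBS ether
Conditions: TBSOTf, 2,6-lutidine, CH2Cl2, −78 → 0 °C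
Reagents that add atoms: TBSOTf, CC(C)(C)[Si](C)(C)OS(=O)(=O)C(F)(F)F
Why: Silylation of the hindered secondary alcohol is needed before the enolate chemistry of Step 22.

**Step 22**
Reactants: 27
Product: 28, bicyclo[3.2.1]octane with C8 quaternary and the Δ16 exocyclic methylene (C15H2)
Conditions: LiHMDS, TMSCl, THF, −78 → 0 °C; then Pd(OAc)2 (1.1 equiv), MeCN, 23 °C
Reagents that add atoms: none
Why: Pd(II) oxidative cycloalkenylation of the silyl ketene acetal (Saegusa/Toyota-type) forms C8–C15 on the C13 isopropenyl face, so the bridge fixes the C8 configuration, and β-H elimination from the methyl regenerates the exocyclic alkene.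

**Step 23**
Reactants: 28
Product: 29, C15 ketone (15-oxo-16-ene)
Conditions: SeO2 (0.3 equiv), t-BuOOH (5 equiv), CH2Cl2, rt
Reagents that add atoms: tert-butyl hydroperoxide, CC(C)(C)OO
Why: Riley/Sharpless allylic oxidation occurs at the only allylic CH2 (C15), since C13 is a bridgehead.

**Step 24**
Reactants: 29
Product: 30, C15 endo allylic alcohol
Conditions: NaBH4, CeCl3·7H2O, MeOH, −78 °C
Reagents that add atoms: none
Why: Luche 1,2-reduction delivers hydride from the less hindered exo face of the bicyclo[3.2.1]octane, giving the endo C15–OH of the target.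

**Step 25**
Reactants: 30
Product: 31, Guidongnin
Conditions: HF·pyridine, THF/pyridine, 23 → 40 °C
Reagents that add atoms: none
Why: Fluoride removal of the C11 TBS ether completes the synthesis; all eight stereocentres are already fixed (C4 and C5 in Step 2, C10 in Step 6, C13 in Step 9, C9 in Step 18, C11 in Step 20, C8 in Step 22, C15 in Step 24).

## Compound list
number | name | SMILES | role
1 | (2E)-penta-2,4-dien-1-ol | C=C/C=C/CO | starting material
2 | TBS ether of 1 | C=C/C=C/CO[Si](C)(C)C(C)(C)C | intermediate
3 | 4-methylfuran-2(5H)-one | CC1=CC(=O)OC1 | starting material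
4 | cis-fused bicyclic γ-lactone, Δ1 alkene, C20 CH2OTBS | CC(C)(C)[Si](C)(C)OC[C@H]1C=CC[C@@]2(C)COC(=O)[C@@H]12 | intermediate
5 | saturated lactone | CC(C)(C)[Si](C)(C)OC[C@H]1CCC[C@@]2(C)COC(=O)[C@@H]12 | intermediate
6 | C20 primary alcohol | OC[C@H]1CCC[C@@]2(C)COC(=O)[C@@H]12 | intermediate
7 | C20 aldehyde (C10 epimerizable) | O=CC1CCC[C@@]2(C)COC(=O)[C@@H]12 | intermediate
8 | methyl acrylate | C=CC(=O)OC | starting material
9 | Michael adduct, C10 quaternary | COC(=O)CC[C@]1(C=O)CCC[C@@]2(C)COC(=O)[C@@H]12 | intermediate
10 | spiro-δ-lactone/γ-lactone | O=C1CC[C@]2(CO1)CCC[C@@]3(C)COC(=O)[C@@H]23 | intermediate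
11 | (TBSO)acetaldehyde | CC(C)(C)[Si](C)(C)OCC=O | starting material
12 | methyl (triphenylphosphoranylidene)acetate | COC(=O)C=P(c1ccccc1)(c1ccccc1)c1ccccc1 | starting material
13 | methyl (E)-4-(TBSO)but-2-enoate | COC(=O)/C=C/CO[Si](C)(C)C(C)(C)C | intermediate
14 | isopropenylboronic acid pinacol ester | CC(=C)B1OC(C)(C)C(C)(C)O1 | starting material
15 | methyl (S)-3-isopropenyl-4-(TBSO)butanoate | COC(=O)C[C@@H](C(C)=C)CO[Si](C)(C)C(C)(C)C | intermediate
16 | aldehyde | O=CC[C@@H](C(C)=C)CO[Si](C)(C)C(C)(C)C | intermediate
17 | dimethyl acetal | COC(OC)C[C@@H](C(C)=C)CO[Si](C)(C)C(C)(C)C | intermediate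
18 | alcohol | COC(OC)C[C@@H](C(C)=C)CO | intermediate
19 | (S)-iodide | COC(OC)C[C@@H](C(C)=C)CI | intermediate
20 | C8-alkylated δ-lactone (C8 unspecified) | COC(OC)C[C@@H](C(C)=C)CC1C[C@]2(COC1=O)CCC[C@@]3(C)COC(=O)[C@@H]23 | intermediate
21 | α-phenylseleno lactone | COC(OC)C[C@@H](C(C)=C)CC1([Se]c4ccccc4)C[C@]2(COC1=O)CCC[C@@]3(C)COC(=O)[C@@H]23 | intermediate
22 | unsaturated spirolactone | COC(OC)C[C@@H](C(C)=C)CC1=C[C@]2(COC1=O)CCC[C@@]3(C)COC(=O)[C@@H]23 | intermediate
23 | aldehyde | O=CC[C@@H](C(C)=C)CC1=C[C@]2(COC1=O)CCC[C@@]3(C)COC(=O)[C@@H]23 | intermediate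
24 | ring-C tetracycle, C11-OH and C8 unspecified | C=C(C)[C@@H]1CC(O)[C@H]2[C@@]3(CCC[C@@]4(C)COC(=O)[C@H]43)COC(=O)C2C1 | intermediate
25 | C11 ketone | C=C(C)[C@@H]1CC(=O)[C@H]2[C@@]3(CCC[C@@]4(C)COC(=O)[C@H]43)COC(=O)C2C1 | intermediate
26 | C11 alcohol (configured) | C=C(C)[C@@H]1C[C@@H](O)[C@H]2[C@@]3(CCC[C@@]4(C)COC(=O)[C@H]43)COC(=O)C2C1 | intermediate
27 | C11 TBS ether | C=C(C)[C@@H]1C[C@@H](O[Si](C)(C)C(C)(C)C)[C@H]2[C@@]3(CCC[C@@]4(C)COC(=O)[C@H]43)COC(=O)C2C1 | intermediate
28 | bicyclo[3.2.1] bislactone, 11-OTBS | C=C1[C@@H]2C[C@@H](O[Si](C)(C)C(C)(C)C)[C@H]3[C@@]4(CCC[C@@]5(C)COC(=O)[C@H]54)COC(=O)[C@]3(C2)C1 | intermediate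
29 | 15-oxo-16-ene | C=C1[C@@H]2C[C@@H](O[Si](C)(C)C(C)(C)C)[C@H]3[C@@]4(CCC[C@@]5(C)COC(=O)[C@H]54)COC(=O)[C@]3(C2)C1=O | intermediate
30 | 15-endo-ol, 11-OTBS | C=C1[C@@H]2C[C@@H](O[Si](C)(C)C(C)(C)C)[C@H]3[C@@]4(CCC[C@@]5(C)COC(=O)[C@H]54)COC(=O)[C@]3(C2)[C@@H]1O | intermediate
31 | Guidongnin | C=C1[C@@H]2C[C@@H](O)[C@H]3[C@@]4(CCC[C@@]5(C)COC(=O)[C@H]54)COC(=O)[C@]3(C2)[C@@H]1O | target

## Totals
Total steps: 25. Longest linear sequence: 19 steps (1–7, then 14–25); the chain branch (Steps 8–13) runs in parallel.

## Three steps most likely to fail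
1. **Step 2, the enantioselective Diels–Alder of the trisubstituted butenolide (proposed new method).** It forms a quaternary centre with a poorly reactive dienophile.
   - Fallback: run the Diels–Alder racemic with Me2AlCl or BF3·OEt2 (known Lewis-acid butenolide chemistry), then resolve at alcohol 6 by lipase-catalysed acetylation or by separating camphanate diastereomers.
2. **Step 18, the SmI2 6-endo ketyl–enoate cyclization.** The acceptor β-carbon sits next to the spiro quaternary centre, and 5-exo or pinacol pathways compete.
   - Fallback: switch to a conjugate-addition/RCM approach. Add vinylMgBr/CuI at C9 of the unsaturated lactone and trap the enolate at C8 with a C14–C13(isopropenyl)–CH=CH2 iodide. Close ring C by RCM (Grubbs II) to the C11=C12 alkene. Then epoxidize and open the epoxide with LiAlH4 at C12 to give C11–OH.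
3. **Step 22, the Pd(II) cycloalkenylation.** The C8 ketene acetal must form selectively over the γ-lactone and the axial isopropenyl conformer must be reachable.
   - Fallback: use a polar alkylation instead. Brominate the isopropenyl methyl (NBS, AIBN) to the 2-(bromomethyl)allyl unit, then close the ring by intramolecular LDA enolate alkylation (C8 to the CH2Br carbon). This gives the same bicyclo[3.2.1]octane with exocyclic methylene, because the two terminal carbons of the isopropenyl group are interchangeable.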